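**Retrosynthetic overview**

Locants used throughout: ring C1–C10 with C3–OH, C4–CH3 (C15), C4=C5 (Z), C6–O (lactone), C7–C11, C9–O-angeloyl, C10–OH/CH3 (C14); lactone C11(=C13H2)–C12(=O)–O–C6. Endgame: target 33 ⇐ desilylation ⇐ 9-O-angeloylation ⇐ (9S)-alcohol ⇐ C9 ketone 28.
Key disconnection C7–C11: the trans-fused α-methylene-γ-butyrolactone 28 is the Rauhut–Currier isomer of the 6-O-acryloyl (4Z,7E)-cyclodeca-4,7-dien-9-one 27. The enabling feature is that C7 lies between the oxygen-bearing C6 and C8–C9(O) of the ten-membered ring: at the ketone level C7=C8–C9=O is an enone with C7 as β-carbon, and the O6-acrylate delivers its α-carbon C11 to C7 through the five-membered ring O–C12–C11–C7–C6 while C13 stays as the exocyclic methylene.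
Ten-membered carbocycle: C8–C9 by intramolecular Nozaki–Hiyama–Kishi reaction of an (E)-vinyl iodide with a non-enolizable aldehyde, then oxidation to the enone (C9 epimers converge).
Chain: C3–C4 by intermolecular Nozaki–Hiyama–Kishi coupling of Z-vinyl iodide 14 (C4–C8, C15; C6 from a catalytic asymmetric alkynylation) with aldehyde 6 (C9, C10, C14, C1–C3 from (R)-2-methylglycidol); C3 by CBS reduction.
Order of ring formation: carbocycle first (step 15), lactone second (step 19).

Key step: step 19

Assumption (step 6): the (S,S)-ProPhenol–zinc catalyst is taken to deliver the alkynyl group to the Si face of enal 10; if the sense of induction is opposite, the (R,R)-ligand is used and nothing else changes.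
Remark: the CIP label at C6 changes between R and S along the route only because substituent priorities change; its spatial arrangement is that of the target from step 6 on.

**Route**

Step 1
Reactants: 1 (R)-2-methylglycidol; 2 allylmagnesium chloride
Product: 3 (S)-2-methylhex-5-ene-1,2-diol
Conditions: 2 (2.5 equiv), CuI (10 mol%), THF, −40 → 0 °C; aq. NH4Cl
Reagents that add atoms: none
Why: Copper-catalysed SN2 opening of the 2,2-disubstituted epoxide at its unsubstituted CH2 terminus by the allyl Grignard reagent (the first equivalent only deprotonates the hydroxyl and the Payne rearrangement of this glycidol is degenerate), so the quaternary carbinol C10 comes unchanged from 1 and no new stereocentre is formed.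

Step 2
Reactants: 3 (S)-2-methylhex-5-ene-1,2-diol
Product: 4 (S)-2-methyl-1,2-bis(triethylsilyloxy)hex-5-ene
Conditions: TESOTf (2.5 equiv), 2,6-lutidine, CH2Cl2, −78 → 0 °C
Reagents that add atoms: triethylsilyl trifluoromethanesulfonate CC[Si](CC)(CC)OS(=O)(=O)C(F)(F)F
Why: Silyl triflate with 2,6-lutidine silylates the primary and the hindered tertiary hydroxyl in one operation, the primary TES ether being the latent C9 aldehyde.

Step 3
Reactants: 4 (S)-2-methyl-1,2-bis(triethylsilyloxy)hex-5-ene
Product: 6 (S)-4-methyl-4,5-bis(triethylsilyloxy)pentanal, via ozonide 5 (not isolated)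
Conditions: O3, CH2Cl2, −78 °C; PPh3, −78 °C → rt
Reagents that add atoms: ozone [O-][O+]=O
Why: Ozonolysis of the only alkene through the 1,2,4-trioxolane and reductive work-up with PPh3 gives the C3 aldehyde, silyl ethers being inert and no stereocentre being touched.

Step 4
Reactants: 7 but-2-yn-1-ol
Product: 9 (Z)-3-iodobut-2-en-1-ol, via cyclic alkenylaluminate 8 (not isolated)
Conditions: Red-Al, THF, 0 °C → rt; I2, THF, −78 → 0 °C
Reagents that add atoms: iodine II
Why: Alkoxide-directed trans-hydroalumination of the propargylic alcohol places aluminium on the distal carbon within a five-membered ring and iodinolysis with retention gives the Z-iodide, which fixes the C4=C5 geometry of the target.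

Step 5
Reactants: 9 (Z)-3-iodobut-2-en-1-ol
Product: 10 (Z)-3-iodobut-2-enal
Conditions: MnO2, CH2Cl2, rt, dark
Reagents that add atoms: none
Why: Neutral heterogeneous MnO2 oxidation of the allylic alcohol gives the β-iodo enal without Z to E isomerization.

Step 6
Reactants: 10 (Z)-3-iodobut-2-enal; 11 (trimethylsilyl)acetylene
Product: 13 (3R,4Z)-5-iodo-1-(trimethylsilyl)hex-4-en-1-yn-3-ol, via alkynylzinc 12 (not isolated)
Conditions: 11, Me2Zn, (S,S)-ProPhenol (20 mol%), Ph3P=O (40 mol%), toluene, 0 °C; then 10, 4 °C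
Reagents that add atoms: none
Why: Catalytic enantioselective alkynylation of an α,β-unsaturated aldehyde with an alkynylzinc formed in situ under dinuclear Zn–ProPhenol control, in which addition to the Si face of the aldehyde sets C6 (3R in 13).

Step 7
Reactants: 13 (3R,4Z)-5-iodo-1-(trimethylsilyl)hex-4-en-1-yn-3-ol
Product: 14 (3R,4Z)-5-iodo-3-(triethylsilyloxy)-1-(trimethylsilyl)hex-4-en-1-yne
Conditions: TESCl, imidazole, CH2Cl2, 0 °C
Reagents that add atoms: chlorotriethylsilane CC[Si](Cl)(CC)CC
Why: Standard silylation of the secondary alcohol, TES being chosen because it is later removed from C6 in the presence of the tertiary TES and the TBS ether.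

Step 8
Reactants: 14 (3R,4Z)-5-iodo-3-(triethylsilyloxy)-1-(trimethylsilyl)hex-4-en-1-yne; 6 (S)-4-methyl-4,5-bis(triethylsilyloxy)pentanal
Product: 15 acyclic C3 carbinol (6R,10S,4Z; both C3 epimers): chain C9–C10–C1–C2–C3–C4=C5–C6–C7≡C8 with 3-OH, 6-OTES, 9-OTES, 10-OTES, 8-SiMe3
Conditions: CrCl2 (4 equiv), NiCl2 (2 mol%), DMSO, rt; 6 (1.3 equiv)
Reagents that add atoms: none
Why: Nozaki–Hiyama–Kishi coupling (Ni-mediated insertion into the C–I bond, transmetalation to Cr(III), addition to the aldehyde) joins C4 to C3 with retention of the Z geometry and avoids the 1,4-silyl migration that threatens a cis-γ-silyloxy vinyllithium, while C3 is expected to form without control and is corrected in steps 9 and 10.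

Step 9
Reactants: 15 acyclic C3 carbinol (both C3 epimers)
Product: 16 acyclic (6R,10S,4Z)-C3 ketone (Z-enone), other groups as in 15
Conditions: Dess–Martin periodinane, NaHCO3, CH2Cl2, 0 °C → rt
Reagents that add atoms: none
Why: Dess–Martin oxidation converges both C3 epimers into one Z-enone under buffered, non-isomerizing conditions.

Step 10
Reactants: 16 acyclic C3 ketone
Product: 17 acyclic (3S,6R,10S,4Z)-C3 alcohol
Conditions: (R)-Me-CBS (0.5 equiv), catecholborane, toluene, −78 °C
Reagents that add atoms: none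
Why: Corey–Bakshi–Shibata reduction, in which the α-methyl alkenyl group acts as the large and the CH2 chain as the small ketone substituent, so the (R)-catalyst should deliver hydride to give the 3S alcohol by clean 1,2-reduction.

Step 11
Reactants: 17 acyclic (3S)-alcohol
Product: 18 acyclic (3S,6R,10S,4Z)-3-O-TBS ether
Conditions: TBSCl, imidazole, DMF, rt
Reagents that add atoms: tert-butyldimethylsilyl chloride CC(C)(C)[Si](C)(C)Cl
Why: Standard silylation, TBS at C3 being stable to the later selective removal of the C6 TES ether.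

Step 12
Reactants: 18 acyclic 3-O-TBS ether
Product: 19 acyclic (3S,6R,10S,4Z)-terminal alkyne (C7≡C8–H)
Conditions: K2CO3 (cat.), MeOH, 0 °C
Reagents that add atoms: none
Why: Methoxide-mediated protodesilylation of the alkynylsilane, fast enough at 0 °C to leave the TES and TBS ethers in place.

Step 13
Reactants: 19 acyclic terminal alkyne
Product: 21 acyclic (3S,6R,10S,4Z,7E)-C8 vinyl iodide, via alkenylzirconocene 20 (not isolated)
Conditions: Cp2Zr(H)Cl, THF, rt; I2, 0 °C
Reagents that add atoms: iodine II
Why: Hydrozirconation of the terminal alkyne is a syn addition that places Zr on the terminal carbon C8 and iodinolysis proceeds with retention to the (E)-vinyl iodide, the trisubstituted alkene being inert to Cp2Zr(H)Cl.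

Step 14
Reactants: 21 acyclic C8 vinyl iodide
Product: 22 acyclic (3S,6R,10S,4Z,7E)-C9 aldehyde with C8 vinyl iodide
Conditions: (COCl)2, DMSO, CH2Cl2, −78 → −40 °C; Et3N, −78 → 0 °C
Reagents that add atoms: none
Why: Swern conditions cleave the unhindered primary TES ether through the activated sulfonium species and oxidize it in the same flask to the aldehyde, while the secondary and tertiary silyl ethers are expected to survive and the aldehyde, lacking an α-hydrogen, cannot epimerize.

Step 15
Reactants: 22 acyclic iodo aldehyde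
Product: 23 (3S,6S,10S,4Z,7E)-3-(TBSO)-6,10-bis(TESO)-4,10-dimethylcyclodeca-4,7-dien-9-ol (skeleton locants; both C9 epimers)
Conditions: CrCl2 (10 equiv), NiCl2 (10 mol%), DMSO/THF, rt, slow addition, 2 mM
Reagents that add atoms: none
Why: Intramolecular Nozaki–Hiyama–Kishi reaction at high dilution, helped by the Z-alkene C4=C5 that pre-bends the chain and by the non-enolizable aldehyde, the configuration formed at C9 being irrelevant because it is erased in step 16.

Step 16
Reactants: 23 macrocyclic allylic alcohol (both C9 epimers)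
Product: 24 (3S,6S,10S,4Z,7E)-3-(TBSO)-6,10-bis(TESO)-4,10-dimethylcyclodeca-4,7-dien-9-one
Conditions: Dess–Martin periodinane, NaHCO3, CH2Cl2, 0 °C
Reagents that add atoms: none
Why: Dess–Martin oxidation of the allylic alcohol converges both C9 epimers into the E-enone that activates C7.

Step 17
Reactants: 24 macrocyclic enone
Product: 25 (3S,6S,10S,4Z,7E)-6-hydroxy-3-(TBSO)-10-(TESO)-4,10-dimethylcyclodeca-4,7-dien-9-one
Conditions: PPTS (cat.), MeOH/CH2Cl2, 0 °C
Reagents that add atoms: none
Why: Mild acid-catalysed methanolysis removes the secondary allylic TES ether faster than the hindered tertiary TES ether next to the carbonyl and the TBS ether.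

Step 18
Reactants: 25 macrocyclic γ-hydroxy enone; 26 acryloyl chloride
Product: 27 (3S,6S,10S,4Z,7E)-6-acryloyloxy-3-(TBSO)-10-(TESO)-4,10-dimethylcyclodeca-4,7-dien-9-one
Conditions: 26, iPr2NEt, CH2Cl2, −78 → −20 °C
Reagents that add atoms: none
Why: O-Acylation of the secondary alcohol with the acid chloride and a hindered amine base at low temperature installs C11–C13 on O6.

Step 19
Reactants: 27 macrocyclic 6-O-acryloyl enone
Product: 28 (3S,6R,7S,10S,4Z)-3-(TBSO)-10-(TESO)-9-oxogermacra-4,11(13)-dien-12,6-olide (trans-fused α-methylene-γ-butyrolactone)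
Conditions: PMe3 (20 mol%), PhOH (20 mol%), THF (0.01 M), 0 °C → rt
Reagents that add atoms: none
Why: PMe3 adds reversibly to the unsubstituted acrylate terminus C13, the phosphonium enolate so formed attacks through C11 the β-carbon C7 of the ring enone, and proton transfer from C11 to the C8 enolate followed by E1cB loss of PMe3 restores the C11=C13 methylene, so the step is an isomerization with no by-product. The closest known reaction type is the phosphine-catalysed intramolecular Rauhut–Currier cyclization of γ-acryloyloxy enones (4-acryloyloxy-cyclohexadienones) to α-methylene-γ-butyrolactones. The lactone ring (O–C12–C11–C7–C6) closes in the 5-exo-trig mode onto C7=C8. The new stereocentre C7 is controlled by C6 through the ring fusion: the O6 tether can reach C7 only in conformers in which the ring torsion C5–C6–C7=C8 is anticlinal to antiperiplanar (C6–H near the enone plane), the normal arrangement next to an E double bond in a ten-membered ring, and this leads to H6/H7 trans (7S), whereas the syn-periplanar torsion needed for the cis lactone is strained; a 7Z-enone would be driven to the same C7 configuration by allylic 1,3-strain. The step needs chemoselectivity between the two alkenes that flank C6 and between the two acceptors: only C7=C8 is conjugated (to C9=O), so C4=C5 is inert, and the phosphine prefers the unhindered CH2 terminus of the acrylate over the β-substituted ring enone. Phenol buffers the zwitterion so that the doubly allylic C6–H is not removed, and high dilution suppresses acrylate dimerization.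

Step 20
Reactants: 28 lactone ketone
Product: 29 (3S,6R,7S,9S,10S,4Z)-9-hydroxy-3-(TBSO)-10-(TESO)-germacra-4,11(13)-dien-12,6-olide
Conditions: (R)-Me-CBS (1 equiv), catecholborane, toluene, −78 → −40 °C
Reagents that add atoms: none
Why: Corey–Bakshi–Shibata reduction in which the quaternary C10 is the large and C8H2 the small substituent, so the (R)-catalyst should give the 9S alcohol (the same sense as Felkin–Anh attack anti to the C10–OSi bond), and catecholborane at low temperature does not reduce the α-methylene lactone.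

Step 21
Reactants: 29 (9S)-alcohol; 30 angelic acid
Product: 32 (3S,6R,7S,9S,10S,4Z)-9-angeloyloxy-3-(TBSO)-10-(TESO)-germacra-4,11(13)-dien-12,6-olide, via mixed anhydride 31 (not isolated)
Conditions: 30, 2,4,6-trichlorobenzoyl chloride, Et3N, toluene, rt; then 29, toluene, 80 °C
Reagents that add atoms: none
Why: Yamaguchi-type esterification through the mixed anhydride without DMAP acylates the hindered C9 hydroxyl with retention at C9 and without Z to E isomerization of the angeloyl group to tigloyl.

Step 22
Reactants: 32 bis-silyl ether of the target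
Product: 33 CNP0549192.1, (3S,6R,7S,9S,10S,4Z)-9-angeloyloxy-3,10-dihydroxygermacra-4,11(13)-dien-12,6-olide
Conditions: HF·pyridine, pyridine, THF, 0 °C → rt
Reagents that add atoms: none
Why: Buffered HF·pyridine cleaves both silyl ethers through Si–F bond formation under conditions that neither isomerize the angelate nor add to the α-methylene lactone.

**Compound list**

1 | (R)-2-methylglycidol [(R)-(2-methyloxiran-2-yl)methanol] | C[C@@]1(CO)CO1 | starting material
2 | allylmagnesium chloride | C=CC[Mg]Cl | starting material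
3 | (S)-2-methylhex-5-ene-1,2-diol | C=CCC[C@](C)(O)CO | intermediate
4 | (S)-2-methyl-1,2-bis(triethylsilyloxy)hex-5-ene | C=CCC[C@](C)(O[Si](CC)(CC)CC)CO[Si](CC)(CC)CC | intermediate
5 | ozonide of 4 (3-substituted 1,2,4-trioxolane, epimers at the ring carbon) | C1(CC[C@](C)(O[Si](CC)(CC)CC)CO[Si](CC)(CC)CC)OCOO1 | intermediate
6 | (S)-4-methyl-4,5-bis(triethylsilyloxy)pentanal (C9, C10, C14, C1–C3) | O=CCC[C@](C)(O[Si](CC)(CC)CC)CO[Si](CC)(CC)CC | intermediate
7 | but-2-yn-1-ol | CC#CCO | starting material
8 | sodium cyclic alkoxy(alkenyl)aluminate from 7 (Al on C3 of the butenyl unit, in a five-membered ring with the oxygen) | CC1=CCO[Al-]1(OCCOC)OCCOC.[Na+] | intermediate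
9 | (Z)-3-iodobut-2-en-1-ol | C/C(I)=C/CO | intermediate
10 | (Z)-3-iodobut-2-enal | C/C(I)=C/C=O | intermediate
11 | (trimethylsilyl)acetylene | C#C[Si](C)(C)C | starting material
12 | methyl[(trimethylsilyl)ethynyl]zinc | C[Zn]C#C[Si](C)(C)C | intermediate
13 | (3R,4Z)-5-iodo-1-(trimethylsilyl)hex-4-en-1-yn-3-ol | C/C(I)=C/[C@@H](O)C#C[Si](C)(C)C | intermediate
14 | (3R,4Z)-5-iodo-3-(triethylsilyloxy)-1-(trimethylsilyl)hex-4-en-1-yne | C/C(I)=C/[C@@H](O[Si](CC)(CC)CC)C#C[Si](C)(C)C | intermediate
15 | acyclic C3 carbinol, both C3 epimers (6R,10S,4Z): 3-OH, 6-OTES, 9-OTES, 10-OTES, C7≡C8–SiMe3 | C[Si](C)(C)C#C[C@H](O[Si](CC)(CC)CC)/C=C(/C)C(O)CC[C@](C)(O[Si](CC)(CC)CC)CO[Si](CC)(CC)CC | intermediate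
16 | acyclic (6R,10S,4Z)-C3 ketone (Z-enone) | C[Si](C)(C)C#C[C@H](O[Si](CC)(CC)CC)/C=C(/C)C(=O)CC[C@](C)(O[Si](CC)(CC)CC)CO[Si](CC)(CC)CC | intermediate
17 | acyclic (3S,6R,10S,4Z)-C3 alcohol | C[Si](C)(C)C#C[C@H](O[Si](CC)(CC)CC)/C=C(/C)[C@@H](O)CC[C@](C)(O[Si](CC)(CC)CC)CO[Si](CC)(CC)CC | intermediate
18 | acyclic (3S,6R,10S,4Z)-3-O-TBS ether | C[Si](C)(C)C#C[C@H](O[Si](CC)(CC)CC)/C=C(/C)[C@@H](O[Si](C)(C)C(C)(C)C)CC[C@](C)(O[Si](CC)(CC)CC)CO[Si](CC)(CC)CC | intermediate
19 | acyclic (3S,6R,10S,4Z)-terminal alkyne | C#C[C@H](O[Si](CC)(CC)CC)/C=C(/C)[C@@H](O[Si](C)(C)C(C)(C)C)CC[C@](C)(O[Si](CC)(CC)CC)CO[Si](CC)(CC)CC | intermediate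
20 | (E)-C8 alkenylzirconocene chloride from 19 | Cl[Zr](C1C=CC=C1)(C1C=CC=C1)/C=C/[C@H](O[Si](CC)(CC)CC)/C=C(/C)[C@@H](O[Si](C)(C)C(C)(C)C)CC[C@](C)(O[Si](CC)(CC)CC)CO[Si](CC)(CC)CC | intermediate
21 | acyclic (3S,6R,10S,4Z,7E)-C8 vinyl iodide | I/C=C/[C@H](O[Si](CC)(CC)CC)/C=C(/C)[C@@H](O[Si](C)(C)C(C)(C)C)CC[C@](C)(O[Si](CC)(CC)CC)CO[Si](CC)(CC)CC | intermediate
22 | acyclic (3S,6R,10S,4Z,7E)-C9 aldehyde with C8 vinyl iodide | I/C=C/[C@H](O[Si](CC)(CC)CC)/C=C(/C)[C@@H](O[Si](C)(C)C(C)(C)C)CC[C@](C)(O[Si](CC)(CC)CC)C=O | intermediate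
23 | (3S,6S,10S,4Z,7E)-3-(TBSO)-6,10-bis(TESO)-4,10-dimethylcyclodeca-4,7-dien-9-ol (skeleton locants), both C9 epimers | OC1/C=C/[C@H](O[Si](CC)(CC)CC)/C=C(/C)[C@@H](O[Si](C)(C)C(C)(C)C)CC[C@]1(C)O[Si](CC)(CC)CC | intermediate
24 | (3S,6S,10S,4Z,7E)-3-(TBSO)-6,10-bis(TESO)-4,10-dimethylcyclodeca-4,7-dien-9-one | O=C1/C=C/[C@H](O[Si](CC)(CC)CC)/C=C(/C)[C@@H](O[Si](C)(C)C(C)(C)C)CC[C@]1(C)O[Si](CC)(CC)CC | intermediate
25 | (3S,6S,10S,4Z,7E)-6-hydroxy-3-(TBSO)-10-(TESO)-4,10-dimethylcyclodeca-4,7-dien-9-one | O=C1/C=C/[C@H](O)/C=C(/C)[C@@H](O[Si](C)(C)C(C)(C)C)CC[C@]1(C)O[Si](CC)(CC)CC | intermediate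
26 | acryloyl chloride | C=CC(=O)Cl | starting material
27 | (3S,6S,10S,4Z,7E)-6-acryloyloxy-3-(TBSO)-10-(TESO)-4,10-dimethylcyclodeca-4,7-dien-9-one | O=C1/C=C/[C@H](OC(=O)C=C)/C=C(/C)[C@@H](O[Si](C)(C)C(C)(C)C)CC[C@]1(C)O[Si](CC)(CC)CC | intermediate
28 | (3S,6R,7S,10S,4Z)-3-(TBSO)-10-(TESO)-9-oxogermacra-4,11(13)-dien-12,6-olide | C=C1C(=O)O[C@@H]2/C=C(/C)[C@@H](O[Si](C)(C)C(C)(C)C)CC[C@](C)(O[Si](CC)(CC)CC)C(=O)C[C@@H]12 | intermediate
29 | (3S,6R,7S,9S,10S,4Z)-9-hydroxy-3-(TBSO)-10-(TESO)-germacra-4,11(13)-dien-12,6-olide | C=C1C(=O)O[C@@H]2/C=C(/C)[C@@H](O[Si](C)(C)C(C)(C)C)CC[C@](C)(O[Si](CC)(CC)CC)[C@@H](O)C[C@@H]12 | intermediate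
30 | angelic acid [(Z)-2-methylbut-2-enoic acid] | C/C=C(/C)C(=O)O | starting material
31 | angelic 2,4,6-trichlorobenzoic anhydride | C/C=C(/C)C(=O)OC(=O)c1c(Cl)cc(Cl)cc1Cl | intermediate
32 | (3S,6R,7S,9S,10S,4Z)-9-angeloyloxy-3-(TBSO)-10-(TESO)-germacra-4,11(13)-dien-12,6-olide | C=C1C(=O)O[C@@H]2/C=C(/C)[C@@H](O[Si](C)(C)C(C)(C)C)CC[C@](C)(O[Si](CC)(CC)CC)[C@@H](OC(=O)/C(C)=C\C)C[C@@H]12 | intermediate
33 | CNP0549192.1, (3S,6R,7S,9S,10S,4Z)-9-angeloyloxy-3,10-dihydroxygermacra-4,11(13)-dien-12,6-olide | C=C1C(=O)O[C@@H]2/C=C(/C)[C@@H](O)CC[C@](C)(O)[C@@H](OC(=O)/C(C)=C\C)C[C@@H]12 | target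

**Summary**

Total step count: 22. Longest linear sequence: 19 steps (7 → 33; steps 4–7 and 8–22). The branch from 1 (steps 1–3) joins at step 8.

**Steps most likely to fail and fallbacks**

Step 15 (macrocyclization). The strained (4Z,7E)-cyclodecadiene may close more slowly than the organochromium is protonated or adds intermolecularly, so that reduction of the C–I bond and oligomerization take over.

Step 19 (key step). The phosphine may engage the ring enone, or the zwitterion may act as a base at the doubly allylic C6–H, so that isomerization or oligomerization outruns ring closure; the closure may also proceed with poor control of the ring fusion. The fallback replaces nucleophilic catalysis by a stoichiometric, reversible Michael addition followed by olefination; it sets out from alcohol 25 and comes back at lactone 28. Esterification of 25 with diethylphosphonoacetic acid (DCC, cat. DMAP, CH2Cl2) gives the phosphonoacetate F1. Cs2CO3 in MeCN triggers the intramolecular Michael addition of the stabilized carbanion to C7 under thermodynamic control to give the α-phosphono lactone F2. In the same flask, aqueous formaldehyde with K2CO3 effects Horner–Wadsworth–Emmons methylenation to 28.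

Step 20 (C9 reduction). The conformational bias of the macrocyclic ketone may override the catalyst, giving poor or reversed facial selectivity, or the hydride source may attack the α-methylene lactone. The fallback uses the substrate bias deliberately and corrects C9 during acylation; it sets out from ketone 28 and comes back at angelate 32. Luche reduction of 28 (NaBH4, CeCl3, MeOH, −78 °C), which is 1,2-selective for the ketone, gives the C9-epimeric (9R)-alcohol F3. Mitsunobu esterification of F3 with angelic acid 30 (PPh3, DIAD, toluene) then inverts C9 and installs the angelate in one operation to give 32.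

**Further compounds**

F1 | step 19 | macrocyclic 6-O-(diethylphosphonoacetyl) enone | O=C1/C=C/[C@H](OC(=O)CP(=O)(OCC)OCC)/C=C(/C)[C@@H](O[Si](C)(C)C(C)(C)C)CC[C@]1(C)O[Si](CC)(CC)CC
F2 | step 19 | 11-(diethoxyphosphoryl) 12,6-lactone ketone (C11 epimers) | CCOP(=O)(OCC)C1C(=O)O[C@@H]2/C=C(/C)[C@@H](O[Si](C)(C)C(C)(C)C)CC[C@](C)(O[Si](CC)(CC)CC)C(=O)C[C@@H]12
F3 | step 20 | (9R)-epimer of alcohol 29 | C=C1C(=O)O[C@@H]2/C=C(/C)[C@@H](O[Si](C)(C)C(C)(C)C)CC[C@](C)(O[Si](CC)(CC)CC)[C@H](O)C[C@@H]12
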